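Read every flask at 30 h and ask one thing before charging the next: can that much L get into solution by then? The runs so far are these, and this is what is asked:

| flask | L | X | remark | time |
|---|---|---|---|---|
| larch | 0.16 M | 0.294 M | run made earlier |  |
| cedar | 1.3 M | 0.294 M | run made earlier |  |
| ash | 0.98 M | 0.71 M | run made earlier |  |
| east | 0.30 M | 0.400 M |  | 30 h |
| west | 1.5 M | 1.20 M |  | 30 h |
| south-west | 0.98 M | 0.294 M |  | 30 h |
| north | 0.50 M | 0.600 M |  | 30 h |

| run | time / h | E / % |
|---|---|---|
| larch | 5.00 | 36.5 |
| larch | 10.0 | 84.3 |
| larch | 15.0 | 90.9 |
| larch | 20.0 | 90.3 |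
| larch | 25.0 | 89.0 |
| larch | 30.0 | 90.6 |
| cedar | 5.00 | 6.1 |
| cedar | 10.0 | 9.6 |
| cedar | 15.0 | 18.0 |
| cedar | 20.0 | 23.2 |
| cedar | 25.0 | 29.5 |
| cedar | 30.0 | 36.7 |
| ash | 6.00 | 7.3 |
| ash | 12.0 | 16.5 |
| ash | 20.0 | 28.0 |
| ash | 25.0 | 34.7 |
| ash | 30.0 | 40.2 |

(each reading ± 1 percentage point)

- the flasks put in order of amount of E, in percent of the L charged, best first, at 30 h (east / west / south-west / north)
- the amount of E, in percent of the L charged of the flask you put first, at 30 h
- the amount of E, in percent of the L charged of the flask you put last, at 30 h

- solid, in amounts per volume of the solution: L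
- steps that have been proposed: D <-> E + G; L <-> D; D + X -> Z
- at the start none of L is in solution
- what has only dissolved of L counts as not reacted

Compare larch and cedar at 10.0 h. Larch holds 0.135 M of E and cedar 0.125 M, although cedar's charge is 8.12 times larger, so c_L hardly moves the rate while solid stands. Dissolving is then the rate-limiting step. Larch levels off, so read its 90.6% at 30.0 h as the share of dissolved L that stands as E at that time and this c_X. Divide cedar's 0.477 M of E by that share and you get my 0.527 M, the dissolving capacity: my estimate of the c_L that dissolves by the reading while solid stands. At this c_X, expect a charge below it to give a yield near the share, and a charge above it a yield that falls as capacity over charge, times the share.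

So east and north, charged below it, should lead, while south-west and west, charged above it, trail. Ash, with more X than cedar and, like cedar, charged above the capacity, reached 0.394 M of E, less than cedar, so put east, with less X than north, first. For the next run, charge L below the capacity and keep c_X low.

The forecast, holding that “solid L feeds D at a constant rate”, gives east > north > south-west > west, with 87.5% and 23.5%.

The flasks give east > north > south-west > west, with 84.5% and 24.2%.

    D ⇌ E + G (K = 6.80 M, k = 1.50 × 10⁻⁴ s⁻¹)
    L ⇌ D, rate k2*(cs2 - [D]) while solid is left; crystals form when [D] > cs2 (solubility = 0.830 M, k = 6.40 × 10⁻⁶ s⁻¹)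
    D + X → Z (k = 4.30 × 10⁻⁵ M⁻¹ s⁻¹)

In west at 30.0 h, D is made 1.05 times as fast as it is used up, and it stands at 2.64% with 63.1% of L still solid. In west, the forward step of D to E runs 3.3 times as fast as the step of D to Z. West has dissolved 0.554 M against the capacity of 0.527 M. The forecast's order does not last to a much later reading: at 300 h, south-west holds 65.3% of E and east 59.2%. Now take west's L with X at 0.30 M: the capacity gives 31.8% of E, and that flask gives 29.7%.

Readings and results are simulated with constants of no real substance.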